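**Retrosynthetic overview**
- The gem-diprenyl carbon C5 and the enolised triketone of the six-membered ring are made last, by dearomative double C-prenylation of the only free ring CH of an (R)-7-isobutyryl-4,6-dihydroxy-2-(2-hydroxypropan-2-yl)-2,3-dihydrobenzofuran.
- That phenol comes from its bis-MOM ether by acid, and the tertiary alcohol from a 2-isopropenyl group by Markovnikov hydration, done before any prenyl alkene exists and before acid meets an allylic C2–O bond.
- The strategy rests on the dihydrofuran ring (O1, C2, C3, C3a, C7a): the O1–C2 bond, the C3–C3a bond and the branched three-carbon group on C2 are one isoprene unit laid across an ortho-iodophenol by enantioselective palladium heteroannulation, which sets (R)-C2.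
- The iodophenol comes from phloroglucinol by Friedel–Crafts isobutyrylation, bis-MOM protection and iodination ortho to the ketone-chelated hydroxyl.
- Ring order: the benzene ring is bought, the dihydrofuran ring closes in step 4, and the carbocycle is dearomatised in step 7.

Key step: step 4

Remark: the target is drawn as one enol tautomer of a cyclic β-triketone; the tautomers interconvert freely, so the route aims at this equilibrating compound.

**Step 1**
Reactants: 1 phloroglucinol; 2 isobutyryl chloride
Product: 3 2-methyl-1-(2,4,6-trihydroxyphenyl)propan-1-one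
Conditions: AlCl3 (3.5 equiv), PhNO2, rt → 65 °C; then ice/aq. HCl
Reagents that add atoms: none
Why: Friedel–Crafts C-acylation of the threefold-activated ring, in which the first acyl group deactivates the arene and so holds the reaction at mono-acylation.

**Step 2**
Reactants: 3 2-methyl-1-(2,4,6-trihydroxyphenyl)propan-1-one
Product: 4 1-[2-hydroxy-4,6-bis(methoxymethoxy)phenyl]-2-methylpropan-1-one
Conditions: MOMCl (2.2 equiv), i-Pr2NEt (3 equiv), CH2Cl2, 0 °C → rt
Reagents that add atoms: chloromethyl methyl ether (MOMCl, two equivalents), COCCl
Why: O-alkylation (MOM ether formation) under amine base takes the para hydroxyl and one ortho hydroxyl, while the hydroxyl hydrogen-bonded to the ketone stays free, as is general for 2,4,6-trihydroxyaryl ketones.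

**Step 3**
Reactants: 4 1-[2-hydroxy-4,6-bis(methoxymethoxy)phenyl]-2-methylpropan-1-one
Product: 5 1-[2-hydroxy-3-iodo-4,6-bis(methoxymethoxy)phenyl]-2-methylpropan-1-one
Conditions: NIS (1.05 equiv), DMF, 0 °C → rt, dark
Reagents that add atoms: N-iodosuccinimide, O=C1CCC(=O)N1I
Why: Electrophilic aromatic iodination under neutral, MOM-compatible conditions, expected at C3 next to the free chelated hydroxyl, which is the usual site for halogenation of 2-hydroxy-4,6-dialkoxyaryl ketones.

**Step 4**
Reactants: 5 1-[2-hydroxy-3-iodo-4,6-bis(methoxymethoxy)phenyl]-2-methylpropan-1-one; 6 isoprene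
Product: 7 (R)-1-[4,6-bis(methoxymethoxy)-2-(prop-1-en-2-yl)-2,3-dihydrobenzofuran-7-yl]-2-methylpropan-1-one
Conditions: Pd2(dba)3·CHCl3 (5 mol %), chiral tert-butanesulfinamide-derived monophosphine (TY-Phos type, 20 mol %, enantiomer chosen for the (R) product), NaOPh (2 equiv), isoprene (5 equiv), CH2Cl2, 40–50 °C, sealed tube
Reagents that add atoms: none
Why: Zerovalent palladium inserts into the C–I bond of 5, the arylpalladium adds syn across the unsubstituted vinyl group of isoprene with the aryl going to the terminal CH2, and the resulting 2-methyl-substituted π-allyl divalent palladium species is captured by the neighbouring phenoxide. The closest known reaction is the Larock heteroannulation of ortho-halophenols with 1,3-dienes in its ligand-controlled enantioselective Heck/Tsuji–Trost form. The dihydrofuran ring closes by 5-exo attack of the phenoxide oxygen on the internal allyl carbon, and the seven-membered alternative at the CH2 terminus is disfavoured. The C2 stereocentre is set by the chiral phosphine: the two faces of the allyl unit exchange by π–σ–π through the unsubstituted CH2 terminus, so the configuration follows from the faster C–O forming pathway of the ligand-bound complex, and the ligand antipode is picked to give (R). The step needs closure onto the oxygen next to the acyl-bearing carbon, and this is secured because the other two oxygens are MOM ethers and only the ketone-chelated hydroxyl ortho to iodine is free.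

**Step 5**
Reactants: 7 (R)-1-[4,6-bis(methoxymethoxy)-2-(prop-1-en-2-yl)-2,3-dihydrobenzofuran-7-yl]-2-methylpropan-1-one
Product: 8 (R)-1-[2-(2-hydroxypropan-2-yl)-4,6-bis(methoxymethoxy)-2,3-dihydrobenzofuran-7-yl]-2-methylpropan-1-one
Conditions: Co(acac)2 (20 mol %), PhSiH3 (2 equiv), O2 (1 atm), THF, rt
Reagents that add atoms: dioxygen, O=O
Why: Mukaiyama hydration, in which hydrogen-atom transfer from a cobalt hydride to the only alkene gives the tertiary radical that is trapped by O2 and reduced to the Markovnikov alcohol, with the neighbouring C2 stereocentre untouched and still (R).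

**Step 6**
Reactants: 8 (R)-1-[2-(2-hydroxypropan-2-yl)-4,6-bis(methoxymethoxy)-2,3-dihydrobenzofuran-7-yl]-2-methylpropan-1-one
Product: 9 (R)-1-[4,6-dihydroxy-2-(2-hydroxypropan-2-yl)-2,3-dihydrobenzofuran-7-yl]-2-methylpropan-1-one
Conditions: HCl (2 M) in MeOH, 40 °C
Reagents that add atoms: none
Why: Acid-catalysed acetal methanolysis removes both aryl MOM ethers, while the tertiary alcohol, whose cation would be destabilised by the adjacent ether oxygen, and the now non-allylic C2–O bond should hold under these mild conditions.

**Step 7**
Reactants: 9 (R)-1-[4,6-dihydroxy-2-(2-hydroxypropan-2-yl)-2,3-dihydrobenzofuran-7-yl]-2-methylpropan-1-one; 10 prenyl bromide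
Product: 12 (2R)-7-[(Z)-1-hydroxy-2-methylpropylidene]-2-(2-hydroxypropan-2-yl)-5,5-bis(3-methylbut-2-en-1-yl)-2,3-dihydro-1-benzofuran-4,6(5H,7H)-dione (Garcinielliptone HC), via 5-prenyl phenol 11 (not isolated)
Conditions: prenyl bromide (2.3 equiv in all), 10% aq. KOH, 0 °C → rt; then 1 M HCl to pH 3
Reagents that add atoms: prenyl bromide (second equivalent), CC(C)=CCBr
Why: Dearomative double C-prenylation of the acylphloroglucinol dianion (the lupulone-type gem-dialkylation) should consume two equivalents of prenyl bromide at C5, the only unsubstituted ring carbon and the one flanked by both phenoxide oxygens, the first equivalent giving phenol 11 and the second alkylating the same carbon again, with water as hydrogen-bonding solvent disfavouring O-alkylation and with no stereocentre formed or disturbed.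

**Compound list**
1 | phloroglucinol (benzene-1,3,5-triol) | Oc1cc(O)cc(O)c1 | starting material
2 | isobutyryl chloride | CC(C)C(Cl)=O | starting material
3 | 2-methyl-1-(2,4,6-trihydroxyphenyl)propan-1-one | CC(C)C(=O)c1c(O)cc(O)cc1O | intermediate
4 | 1-[2-hydroxy-4,6-bis(methoxymethoxy)phenyl]-2-methylpropan-1-one | CC(C)C(=O)c1c(O)cc(OCOC)cc1OCOC | intermediate
5 | 1-[2-hydroxy-3-iodo-4,6-bis(methoxymethoxy)phenyl]-2-methylpropan-1-one | CC(C)C(=O)c1c(O)c(I)c(OCOC)cc1OCOC | intermediate
6 | isoprene | C=CC(C)=C | starting material
7 | (R)-1-[4,6-bis(methoxymethoxy)-2-(prop-1-en-2-yl)-2,3-dihydrobenzofuran-7-yl]-2-methylpropan-1-one | CC(C)C(=O)c1c(OCOC)cc(OCOC)c2c1O[C@@H](C(C)=C)C2 | intermediate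
8 | (R)-1-[2-(2-hydroxypropan-2-yl)-4,6-bis(methoxymethoxy)-2,3-dihydrobenzofuran-7-yl]-2-methylpropan-1-one | CC(C)C(=O)c1c(OCOC)cc(OCOC)c2c1O[C@@H](C(C)(C)O)C2 | intermediate
9 | (R)-1-[4,6-dihydroxy-2-(2-hydroxypropan-2-yl)-2,3-dihydrobenzofuran-7-yl]-2-methylpropan-1-one | CC(C)C(=O)c1c(O)cc(O)c2c1O[C@@H](C(C)(C)O)C2 | intermediate
10 | prenyl bromide (1-bromo-3-methylbut-2-ene) | CC(C)=CCBr | starting material
11 | (R)-1-[4,6-dihydroxy-2-(2-hydroxypropan-2-yl)-5-(3-methylbut-2-en-1-yl)-2,3-dihydrobenzofuran-7-yl]-2-methylpropan-1-one | CC(C)C(=O)c1c(O)c(CC=C(C)C)c(O)c2c1O[C@@H](C(C)(C)O)C2 | intermediate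
12 | Garcinielliptone HC, (2R)-7-[(Z)-1-hydroxy-2-methylpropylidene]-2-(2-hydroxypropan-2-yl)-5,5-bis(3-methylbut-2-en-1-yl)-2,3-dihydro-1-benzofuran-4,6(5H,7H)-dione | CC(C)=CCC1(CC=C(C)C)C(=O)C2=C(O[C@@H](C(C)(C)O)C2)/C(=C(/O)C(C)C)C1=O | target

**Step count**
Total steps: 7. Longest linear sequence: 7 steps.

**Steps most likely to fail**

1. Step 4. Oxidative addition and diene insertion at the doubly ortho-substituted, electron-rich aryl iodide may be slow, so that protodeiodination or β-hydride elimination to an open-chain aryl diene takes over. Iodide and the chelating acyl phenoxide may also disturb the ligand sphere and lower the facial selectivity of C–O bond formation. Fallback, setting out from 5 and coming back at 8: the stereocentre would be set by reagent-controlled epoxidation instead of by a palladium ligand. Stille coupling of 5 with tributyl(3-methylbut-2-en-1-yl)stannane (Pd(PPh3)4, DMF, 80 °C) should give the ortho-prenylphenol F1. Acetylation (Ac2O, pyridine, DMAP) should give the aryl acetate F2. Shi epoxidation (KHSO5 supplied as the triple salt 2KHSO5·KHSO4·K2SO4, K2CO3 buffer, MeCN/dimethoxymethane/H2O, 0 °C, with the fructose-derived ketone of the enantiomeric series that gives the (S)-oxirane) should give the (S)-epoxide F3. K2CO3 in MeOH would then cleave the acetate, and the phenoxide would open the epoxide at its secondary carbon (5-exo, inversion) to give 8 directly, so that step 5 is not needed.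

2. Step 7. O-alkylation of the phenoxides or of the product enolate may compete with C-alkylation, the second prenyl group may enter at the ring-fusion carbon C3a instead of C5, or a third alkylation may follow. Fallback, setting out from 9 and coming back at 12: a soft π-allyl electrophile, whose O-allylation is reversible under palladium catalysis, would replace the alkyl halide. Treatment of 9 with allyl methyl carbonate (2.5 equiv) and Pd(PPh3)4 in THF at rt should give the dearomatised 5,5-diallyl dione F4. Double cross-metathesis of F4 with 2-methylbut-2-ene (second-generation Grubbs catalyst, (SIMes)(PCy3)Cl2Ru=CHPh, CH2Cl2, 40 °C) should convert both allyl groups into prenyl groups and give 12.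

3. Step 3. Iodination may go to C5 between the two MOM ethers (para to the free hydroxyl) or twice, and traces of HI may strip a MOM group. Fallback, setting out from 3 and coming back at 5: the halogen would be introduced while the two ring CH positions are still equivalent. Mono-iodination of 3 (NIS, 1.0 equiv, MeCN, −20 °C) should give the iodotriol F5, in which either ring position gives the same compound. Bis-MOM protection (MOMCl, i-Pr2NEt, CH2Cl2, 0 °C) should then leave free the most hindered hydroxyl, the one between iodine and the acyl group that stays hydrogen-bonded to the ketone, and give 5.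

**Further compounds**
F1 | step 4 | 1-[2-hydroxy-4,6-bis(methoxymethoxy)-3-(3-methylbut-2-en-1-yl)phenyl]-2-methylpropan-1-one | CC(C)C(=O)c1c(O)c(CC=C(C)C)c(OCOC)cc1OCOC
F2 | step 4 | 3,5-bis(methoxymethoxy)-2-(2-methylpropanoyl)-6-(3-methylbut-2-en-1-yl)phenyl acetate | CC(C)C(=O)c1c(OC(C)=O)c(CC=C(C)C)c(OCOC)cc1OCOC
F3 | step 4 | 2-{[(2S)-3,3-dimethyloxiran-2-yl]methyl}-3,5-bis(methoxymethoxy)-6-(2-methylpropanoyl)phenyl acetate | CC(C)C(=O)c1c(OC(C)=O)c(C[C@@H]2OC2(C)C)c(OCOC)cc1OCOC
F4 | step 7 | (2R)-5,5-diallyl-7-[(Z)-1-hydroxy-2-methylpropylidene]-2-(2-hydroxypropan-2-yl)-2,3-dihydro-1-benzofuran-4,6(5H,7H)-dione | C=CCC1(CC=C)C(=O)C2=C(O[C@@H](C(C)(C)O)C2)/C(=C(/O)C(C)C)C1=O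
F5 | step 3 | 1-(2,4,6-trihydroxy-3-iodophenyl)-2-methylpropan-1-one | CC(C)C(=O)c1c(O)cc(O)c(I)c1O
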